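**Retrosynthetic overview**

1. Locants: ring A (diol ring) C-1 = C(Me)OH, C-2 = CHOH, C-3 bears the linker, C-4 bears isopropenyl; linker C-1''H2–C-2''(=C-3''H2); ring B C-1' (bonded to C-2''), C-3' = CHBr, C-4' = C(Me)OH.
2. Key disconnection C-2''–C-1': a nickel-catalysed reductive cross-electrophile (radical) coupling joins two electrophilic carbons, alkenyl bromide 9 (ring A complete) and secondary bromide 10 (ring B as a masked 4-oxocyclohexyl unit).
3. Enabling feature: C-2'' is a vinylic carbon that can be carried as a 2-bromoallyl group, and C-1' lies para to C-4', on the mirror plane of a 4-oxocyclohexyl radical, so the radical carbon is not stereogenic and no ring-B stereochemistry has to survive the radical step.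
4. Ring A: (S)-carvone supplies C-4; trans-alkylation sets C-3, Rubottom oxidation C-1, hydroxyl-directed reduction C-2.
5. Ring B after coupling: enantiotopic enolisation fixes C-1', axial C–O formation then bromide inversion sets C-3', methyl addition anti to bromine sets C-4'. No ring is constructed; ring A is finished first, the rings are joined, ring B is finished last.

Key step: step 5

Remark (assumption): the sense of enolisation in step 6 is taken from 4-tert-butylcyclohexanone, where the (R,R)-amide is reported to give the (S)-enol silane; if 12 behaves oppositely, the (R,R)-amine is used instead.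

**Route**

Step 1
Reactants: 1 (S)-carvone; 2 2,3-dibromopropene
Product: 3 (5S,6R)-6-(2-bromoprop-2-en-1-yl)-2-methyl-5-(prop-1-en-2-yl)cyclohex-2-en-1-one
Conditions: LiN(i-Pr)2, THF, −78 °C; then 2, DMPU, −78 to −30 °C
Reagents that add atoms: none
Why: Enolate alkylation: the kinetic cross-conjugated lithium enolate attacks the allylic bromide of 2 by SN2 (the vinylic bromide is inert), entering anti to the adjacent isopropenyl group to set the trans C-3/C-4 relationship (3R).

Step 2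
Reactants: 3 (5S,6R)-6-(2-bromoprop-2-en-1-yl)-2-methyl-5-(prop-1-en-2-yl)cyclohex-2-en-1-one
Product: 5 {[(5S,6R)-6-(2-bromoprop-2-en-1-yl)-2-methyl-5-(prop-1-en-2-yl)cyclohex-1-en-1-yl]oxy}trimethylsilane, via lithium enolate 4 (not isolated)
Conditions: LiBH(s-Bu)3, THF, −78 °C; then Me3SiCl, −78 to 0 °C
Reagents that add atoms: chlorotrimethylsilane, C[Si](C)(C)Cl
Why: Conjugate hydride reduction of the α-methyl enone followed by O-silylation traps the regiodefined enolate as the tetrasubstituted silyl enol ether, with no stereocentre formed and the alkenyl bromide and isopropenyl group untouched.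

Step 3
Reactants: 5 {[(5S,6R)-6-(2-bromoprop-2-en-1-yl)-2-methyl-5-(prop-1-en-2-yl)cyclohex-1-en-1-yl]oxy}trimethylsilane
Product: 8 (2R,5S,6R)-6-(2-bromoprop-2-en-1-yl)-2-hydroxy-2-methyl-5-(prop-1-en-2-yl)cyclohexan-1-one, via silyloxy epoxide 6 (not isolated), via 2-silyloxy ketone 7 (not isolated)
Conditions: mCPBA, NaHCO3, CH2Cl2, −20 °C; then 1 M HCl, THF, 0 °C
Reagents that add atoms: 3-chloroperoxybenzoic acid, OOC(=O)c1cccc(Cl)c1
Why: Rubottom oxidation: the electron-rich silyl enol ether is epoxidised much faster than the two 1,1-disubstituted alkenes and anti to the adjacent bromoallyl group (turned pseudoaxial by allylic strain with OSiMe3), so silyl migration and acidic work-up should give the tertiary α-hydroxy ketone with C-1 as R.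

Step 4
Reactants: 8 (2R,5S,6R)-6-(2-bromoprop-2-en-1-yl)-2-hydroxy-2-methyl-5-(prop-1-en-2-yl)cyclohexan-1-one
Product: 9 (1R,2R,3R,4S)-3-(2-bromoprop-2-en-1-yl)-1-methyl-4-(prop-1-en-2-yl)cyclohexane-1,2-diol
Conditions: Me4NBH(OAc)3, MeCN/AcOH, −30 to 0 °C
Reagents that add atoms: none
Why: Hydroxyl-directed triacetoxyborohydride reduction: the tertiary C-1 hydroxyl binds boron and delivers hydride to the same face of the ketone, which should give the trans-diaxial diol (2R, hydroxyl axial and cis to the C-3 side chain).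

Step 5
Reactants: 9 (1R,2R,3R,4S)-3-(2-bromoprop-2-en-1-yl)-1-methyl-4-(prop-1-en-2-yl)cyclohexane-1,2-diol; 10 8-bromo-1,4-dioxaspiro[4.5]decane
Product: 12 4-{3-[(1R,2R,3R,6S)-2,3-dihydroxy-3-methyl-6-(prop-1-en-2-yl)cyclohexyl]prop-1-en-2-yl}cyclohexan-1-one, via dioxolane ketal 11 (not isolated)
Conditions: NiI2 (10 mol %), 4,4'-dimethoxy-2,2'-bipyridine (10 mol %), NaI, pyridine, Zn dust, DMPU, 60 °C; then 1 M HCl, THF, 20 °C
Reagents that add atoms: water, O
Why: Zerovalent nickel inserts into the C(sp2)–Br bond of 9, a monovalent nickel species abstracts bromine from 10 to give the secondary 1,4-dioxaspiro[4.5]decan-8-yl radical, the alkenylnickel bromide captures this radical, and reductive elimination from trivalent nickel forms the C-2''–C-1' bond while Zn returns nickel to the low-valent state. The closest known reaction type is the nickel-catalysed reductive cross-electrophile coupling of alkenyl bromides with secondary alkyl bromides, a union of two electrophilic carbons. No ring is closed and no stereocentre is created, because the radical carbon sits on the mirror plane of the spiro-ketal ring; C-1' becomes stereogenic only in step 6. The step needs cross- over homo-coupling selectivity, secured by the two different activation modes (two-electron oxidative addition for the alkenyl bromide, halogen-atom abstraction for the alkyl bromide), and chemoselectivity, secured because the free diol, the isopropenyl group and the C-3 stereocentre are inert to the nickel/Zn system and the 1,1-disubstituted alkenyl bromide has no alkene geometry to lose. Aqueous HCl in the work-up then hydrolyses the dioxolane of 11 to ketone 12.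

Step 6
Reactants: 12 4-{3-[(1R,2R,3R,6S)-2,3-dihydroxy-3-methyl-6-(prop-1-en-2-yl)cyclohexyl]prop-1-en-2-yl}cyclohexan-1-one
Product: 15 trimethyl{[(4R)-4-{3-[(1R,2R,3R,6S)-3-methyl-6-(prop-1-en-2-yl)-2,3-bis(trimethylsilyloxy)cyclohexyl]prop-1-en-2-yl}cyclohex-1-en-1-yl]oxy}silane, via bis-silyl ether 13 (not isolated), via lithium enolate 14 (not isolated)
Conditions: (S,S)-bis(1-phenylethyl)amine, n-BuLi (3.3 equiv), LiCl, Me3SiCl (6 equiv, internal quench), THF, −78 to 0 °C
Reagents that add atoms: chlorotrimethylsilane, C[Si](C)(C)Cl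
Why: Enantioselective deprotonation: after the two hydroxyls are silylated in the same flask, the C2-symmetric chiral lithium amide removes an axial α-proton from one of the two enantiotopic methylenes and the enolate is silylated at once, so the position of the enol double bond (C-3'=C-4') should fix C-1' as R.

Step 7
Reactants: 16 4-nitrobenzenesulfonyl chloride (2 equiv)
Product: 17 bis(4-nitrobenzenesulfonyl) peroxide
Conditions: 30% H2O2 (1 equiv), K2CO3, EtOH/H2O, −20 °C
Reagents that add atoms: hydrogen peroxide, OO; 4-nitrobenzenesulfonyl chloride (the second equivalent of 16), O=S(=O)(Cl)c1ccc(cc1)[N+](=O)[O-]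
Why: Nucleophilic substitution at sulfonyl sulfur, twice: hydroperoxide anion displaces chloride from one molecule of 16 and the resulting peroxysulfonate anion displaces chloride from a second molecule of 16, so two sulfonyl chlorides and one hydrogen peroxide should give the symmetrical diaryl sulfonyl peroxide, with no stereochemistry involved; the solid is kept cold and used fresh.

Step 8
Reactants: 15 trimethyl{[(4R)-4-{3-[(1R,2R,3R,6S)-3-methyl-6-(prop-1-en-2-yl)-2,3-bis(trimethylsilyloxy)cyclohexyl]prop-1-en-2-yl}cyclohex-1-en-1-yl]oxy}silane; 17 bis(4-nitrobenzenesulfonyl) peroxide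
Product: 18 (1S,5R)-5-{3-[(1R,2R,3R,6S)-3-methyl-6-(prop-1-en-2-yl)-2,3-bis(trimethylsilyloxy)cyclohexyl]prop-1-en-2-yl}-2-oxocyclohexyl 4-nitrobenzenesulfonate
Conditions: EtOAc, −78 to 0 °C
Reagents that add atoms: none
Why: Electrophilic α-sulfonyloxylation of a silyl enol ether by an arenesulfonyl peroxide: C-3' attacks the O–O bond along the axial, chair-like trajectory on the face opposite the equatorial side chain, so the nosylate should be installed axial (3'S) and trans to the side chain, while the enol ether reacts far faster than the two 1,1-disubstituted alkenes.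

Step 9
Reactants: 18 (1S,5R)-5-{3-[(1R,2R,3R,6S)-3-methyl-6-(prop-1-en-2-yl)-2,3-bis(trimethylsilyloxy)cyclohexyl]prop-1-en-2-yl}-2-oxocyclohexyl 4-nitrobenzenesulfonate
Product: 19 (2R,4R)-2-bromo-4-{3-[(1R,2R,3R,6S)-3-methyl-6-(prop-1-en-2-yl)-2,3-bis(trimethylsilyloxy)cyclohexyl]prop-1-en-2-yl}cyclohexan-1-one
Conditions: LiBr (1.0 equiv), acetone, −20 °C
Reagents that add atoms: lithium bromide, [Li+].[Br-]
Why: SN2 displacement of an α-sulfonyloxy ketone by bromide with inversion replaces the axial nosylate from the equatorial side, giving the equatorial bromide (3'R) cis to the side chain, and one equivalent of bromide at low temperature limits the bromide–bromide exchange that would epimerise C-3'.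

Step 10
Reactants: 19 (2R,4R)-2-bromo-4-{3-[(1R,2R,3R,6S)-3-methyl-6-(prop-1-en-2-yl)-2,3-bis(trimethylsilyloxy)cyclohexyl]prop-1-en-2-yl}cyclohexan-1-one
Product: 21 target, via bis-silyl bromohydrin 20 (not isolated)
Conditions: MeMgBr, CeCl3, THF, −78 °C; then 1 M HCl, THF, 0 °C
Reagents that add atoms: methylmagnesium bromide, C[Mg]Br
Why: 1,2-Addition of a methyl organometallic to an α-bromo ketone: methyl enters by equatorial attack on the face opposite the bromine, the usual course for methyl Grignard additions to 2-halocyclohexanones, which should give the tertiary alcohol cis to bromine (4'S, methyl equatorial, hydroxyl axial); this cis-bromohydrin cannot close to an epoxide, and the acidic work-up removes both silyl ethers.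

**Compound list**

1 | (S)-carvone, (5S)-2-methyl-5-(prop-1-en-2-yl)cyclohex-2-en-1-one | CC1=CC[C@@H](CC1=O)C(C)=C | starting material
2 | 2,3-dibromopropene | C=C(Br)CBr | starting material
3 | (5S,6R)-6-(2-bromoprop-2-en-1-yl)-2-methyl-5-(prop-1-en-2-yl)cyclohex-2-en-1-one | C=C(Br)C[C@@H]1[C@@H](C(=C)C)CC=C(C)C1=O | intermediate
4 | lithium (5S,6R)-6-(2-bromoprop-2-en-1-yl)-2-methyl-5-(prop-1-en-2-yl)cyclohex-1-en-1-olate | [Li+].C=C(Br)C[C@@H]1[C@@H](C(=C)C)CCC(C)=C1[O-] | intermediate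
5 | {[(5S,6R)-6-(2-bromoprop-2-en-1-yl)-2-methyl-5-(prop-1-en-2-yl)cyclohex-1-en-1-yl]oxy}trimethylsilane | C=C(Br)C[C@@H]1[C@@H](C(=C)C)CCC(C)=C1O[Si](C)(C)C | intermediate
6 | epoxide of 5: 2-(2-bromoprop-2-en-1-yl)-6-methyl-3-(prop-1-en-2-yl)-1-(trimethylsilyloxy)-7-oxabicyclo[4.1.0]heptane, oxirane oxygen trans to the bromoallyl group and cis to isopropenyl | C=C(Br)C[C@@H]1[C@@H](C(=C)C)CC[C@@]2(C)O[C@@]12O[Si](C)(C)C | intermediate
7 | (2R,5S,6R)-6-(2-bromoprop-2-en-1-yl)-2-methyl-5-(prop-1-en-2-yl)-2-(trimethylsilyloxy)cyclohexan-1-one | C=C(Br)C[C@@H]1[C@@H](C(=C)C)CC[C@@](C)(O[Si](C)(C)C)C1=O | intermediate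
8 | (2R,5S,6R)-6-(2-bromoprop-2-en-1-yl)-2-hydroxy-2-methyl-5-(prop-1-en-2-yl)cyclohexan-1-one | C=C(Br)C[C@@H]1[C@@H](C(=C)C)CC[C@@](C)(O)C1=O | intermediate
9 | (1R,2R,3R,4S)-3-(2-bromoprop-2-en-1-yl)-1-methyl-4-(prop-1-en-2-yl)cyclohexane-1,2-diol | C=C(Br)C[C@@H]1[C@@H](C(=C)C)CC[C@@](C)(O)[C@@H]1O | intermediate
10 | 8-bromo-1,4-dioxaspiro[4.5]decane | BrC1CCC2(CC1)OCCO2 | starting material
11 | (1R,2R,3R,4S)-3-[2-(1,4-dioxaspiro[4.5]decan-8-yl)prop-2-en-1-yl]-1-methyl-4-(prop-1-en-2-yl)cyclohexane-1,2-diol | C=C(C[C@@H]1[C@@H](C(=C)C)CC[C@@](C)(O)[C@@H]1O)C1CCC2(CC1)OCCO2 | intermediate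
12 | 4-{3-[(1R,2R,3R,6S)-2,3-dihydroxy-3-methyl-6-(prop-1-en-2-yl)cyclohexyl]prop-1-en-2-yl}cyclohexan-1-one | C=C(C[C@@H]1[C@@H](C(=C)C)CC[C@@](C)(O)[C@@H]1O)C1CCC(=O)CC1 | intermediate
13 | 4-{3-[(1R,2R,3R,6S)-3-methyl-6-(prop-1-en-2-yl)-2,3-bis(trimethylsilyloxy)cyclohexyl]prop-1-en-2-yl}cyclohexan-1-one | C=C(C[C@@H]1[C@@H](C(=C)C)CC[C@@](C)(O[Si](C)(C)C)[C@@H]1O[Si](C)(C)C)C1CCC(=O)CC1 | intermediate
14 | lithium (4R)-4-{3-[(1R,2R,3R,6S)-3-methyl-6-(prop-1-en-2-yl)-2,3-bis(trimethylsilyloxy)cyclohexyl]prop-1-en-2-yl}cyclohex-1-en-1-olate | [Li+].C=C(C[C@@H]1[C@@H](C(=C)C)CC[C@@](C)(O[Si](C)(C)C)[C@@H]1O[Si](C)(C)C)[C@@H]1CCC([O-])=CC1 | intermediate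
15 | trimethyl{[(4R)-4-{3-[(1R,2R,3R,6S)-3-methyl-6-(prop-1-en-2-yl)-2,3-bis(trimethylsilyloxy)cyclohexyl]prop-1-en-2-yl}cyclohex-1-en-1-yl]oxy}silane | C=C(C[C@@H]1[C@@H](C(=C)C)CC[C@@](C)(O[Si](C)(C)C)[C@@H]1O[Si](C)(C)C)[C@@H]1CCC(O[Si](C)(C)C)=CC1 | intermediate
16 | 4-nitrobenzenesulfonyl chloride | O=S(=O)(Cl)c1ccc(cc1)[N+](=O)[O-] | starting material
17 | bis(4-nitrobenzenesulfonyl) peroxide | O=S(=O)(OOS(=O)(=O)c1ccc(cc1)[N+](=O)[O-])c1ccc(cc1)[N+](=O)[O-] | intermediate
18 | (1S,5R)-5-{3-[(1R,2R,3R,6S)-3-methyl-6-(prop-1-en-2-yl)-2,3-bis(trimethylsilyloxy)cyclohexyl]prop-1-en-2-yl}-2-oxocyclohexyl 4-nitrobenzenesulfonate | C=C(C[C@@H]1[C@@H](C(=C)C)CC[C@@](C)(O[Si](C)(C)C)[C@@H]1O[Si](C)(C)C)[C@@H]1CCC(=O)[C@@H](OS(=O)(=O)c2ccc(cc2)[N+](=O)[O-])C1 | intermediate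
19 | (2R,4R)-2-bromo-4-{3-[(1R,2R,3R,6S)-3-methyl-6-(prop-1-en-2-yl)-2,3-bis(trimethylsilyloxy)cyclohexyl]prop-1-en-2-yl}cyclohexan-1-one | C=C(C[C@@H]1[C@@H](C(=C)C)CC[C@@](C)(O[Si](C)(C)C)[C@@H]1O[Si](C)(C)C)[C@@H]1CCC(=O)[C@H](Br)C1 | intermediate
20 | (1S,2R,4R)-2-bromo-1-methyl-4-{3-[(1R,2R,3R,6S)-3-methyl-6-(prop-1-en-2-yl)-2,3-bis(trimethylsilyloxy)cyclohexyl]prop-1-en-2-yl}cyclohexan-1-ol | C=C(C[C@@H]1[C@@H](C(=C)C)CC[C@@](C)(O[Si](C)(C)C)[C@@H]1O[Si](C)(C)C)[C@@H]1CC[C@](C)(O)[C@H](Br)C1 | intermediate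
21 | (1R,2R,3R,4S)-3-{2-[(1R,3R,4S)-3-bromo-4-hydroxy-4-methylcyclohexyl]prop-2-en-1-yl}-1-methyl-4-(prop-1-en-2-yl)cyclohexane-1,2-diol | C=C(C[C@@H]1[C@@H](C(=C)C)CC[C@@](C)(O)[C@@H]1O)[C@@H]1CC[C@](C)(O)[C@H](Br)C1 | target

**Step count and risks**

Total steps: 10. Longest linear sequence: 9 (steps 1–6 and 8–10; step 7 prepares the reagent for step 8 from two molecules of 16).

Step 8 – what may go wrong: poor facial selectivity (C–O bond formation from the equatorial side, which after step 9 leads to the C-3' epimer) and competing oxidation of the 1,1-disubstituted alkenes. Fallback, from 15 back to 19, sets C-3' by protonation instead of by C–O formation and inversion. Bromination of 15 with N-bromosuccinimide (THF, −78 °C) would give 19 mixed with its C-3' epimer, (2S,4R)-2-bromo ketone F1. Without separation, Me3SiOTf/Et3N would re-enolise both epimers towards the bromine-bearing carbon to the 2-bromo silyl enol ether F2. MeLi (THF, −78 °C) would release lithium bromoenolate F3, and inverse addition to 2,6-di-tert-butyl-4-methylphenol should ketonise it by axial protonation at C-3', leaving bromine equatorial as in 19.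

Step 6 – what may go wrong: insufficient discrimination of the two enantiotopic α-methylenes (perturbation of the chiral amide aggregate by the lithium alkoxides, mismatch with the remote chiral ring A), giving the C-1' epimeric series. Fallback, from 12 to 21, replaces the chiral base by enamine organocatalysis and needs no silyl groups. D-Proline-catalysed α-aminoxylation of 12 with nitrosobenzene (DMSO, 0 °C) should give the (1R,3S)-3-(phenylaminooxy)-4-oxocyclohexyl compound F4, with axial attack on the enamine expected to favour this trans isomer. Zn/AcOH would cleave the N–O bond to the α-hydroxy ketone F5. Selective sulfonylation of the least hindered hydroxyl with 4-nitrobenzenesulfonyl chloride/pyridine would give the α-nosyloxy ketone F6, LiBr in acetone would invert it to the free-diol bromoketone F7, and excess MeMgBr/CeCl3 would give 21.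

Step 5 – what may go wrong: homocoupling or protodehalogenation of the hindered 2-bromoallyl partner, or insertion of the alkenylnickel intermediate into the neighbouring isopropenyl group. Fallback, from 9 back to 12, is a transition-metal-free Zweifel olefination. Silylation of 9 (Et3SiOTf, 2,6-lutidine) would give the bis(triethylsilyl) ether F8, and t-BuLi (Et2O, −78 °C) the alkenyllithium F9. Addition to commercial 2-(1,4-dioxaspiro[4.5]decan-8-yl)-4,4,5,5-tetramethyl-1,3,2-dioxaborolane would give the boronate complex F10. I2 followed by NaOMe/MeOH would trigger 1,2-migration and elimination to the coupled bis-silyl ketal F11, and aqueous HCl/THF would remove the silyl ethers and the dioxolane to give 12.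

**Further compounds**

F1 | step 8 | (2S,4R)-2-bromo-4-{3-[(1R,2R,3R,6S)-3-methyl-6-(prop-1-en-2-yl)-2,3-bis(trimethylsilyloxy)cyclohexyl]prop-1-en-2-yl}cyclohexan-1-one | C=C(C[C@@H]1[C@@H](C(=C)C)CC[C@@](C)(O[Si](C)(C)C)[C@@H]1O[Si](C)(C)C)[C@@H]1CCC(=O)[C@@H](Br)C1
F2 | step 8 | {[(4R)-2-bromo-4-{3-[(1R,2R,3R,6S)-3-methyl-6-(prop-1-en-2-yl)-2,3-bis(trimethylsilyloxy)cyclohexyl]prop-1-en-2-yl}cyclohex-1-en-1-yl]oxy}trimethylsilane | C=C(C[C@@H]1[C@@H](C(=C)C)CC[C@@](C)(O[Si](C)(C)C)[C@@H]1O[Si](C)(C)C)[C@@H]1CCC(O[Si](C)(C)C)=C(Br)C1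
F3 | step 8 | lithium (4R)-2-bromo-4-{3-[(1R,2R,3R,6S)-3-methyl-6-(prop-1-en-2-yl)-2,3-bis(trimethylsilyloxy)cyclohexyl]prop-1-en-2-yl}cyclohex-1-en-1-olate | [Li+].C=C(C[C@@H]1[C@@H](C(=C)C)CC[C@@](C)(O[Si](C)(C)C)[C@@H]1O[Si](C)(C)C)[C@@H]1CCC([O-])=C(Br)C1
F4 | step 6 | (2S,4R)-4-{3-[(1R,2R,3R,6S)-2,3-dihydroxy-3-methyl-6-(prop-1-en-2-yl)cyclohexyl]prop-1-en-2-yl}-2-(phenylaminooxy)cyclohexan-1-one | C=C(C[C@@H]1[C@@H](C(=C)C)CC[C@@](C)(O)[C@@H]1O)[C@@H]1CCC(=O)[C@@H](ONc2ccccc2)C1
F5 | step 6 | (2S,4R)-4-{3-[(1R,2R,3R,6S)-2,3-dihydroxy-3-methyl-6-(prop-1-en-2-yl)cyclohexyl]prop-1-en-2-yl}-2-hydroxycyclohexan-1-one | C=C(C[C@@H]1[C@@H](C(=C)C)CC[C@@](C)(O)[C@@H]1O)[C@@H]1CCC(=O)[C@@H](O)C1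
F6 | step 6 | (1S,5R)-5-{3-[(1R,2R,3R,6S)-2,3-dihydroxy-3-methyl-6-(prop-1-en-2-yl)cyclohexyl]prop-1-en-2-yl}-2-oxocyclohexyl 4-nitrobenzenesulfonate | C=C(C[C@@H]1[C@@H](C(=C)C)CC[C@@](C)(O)[C@@H]1O)[C@@H]1CCC(=O)[C@@H](OS(=O)(=O)c2ccc(cc2)[N+](=O)[O-])C1
F7 | step 6 | (2R,4R)-2-bromo-4-{3-[(1R,2R,3R,6S)-2,3-dihydroxy-3-methyl-6-(prop-1-en-2-yl)cyclohexyl]prop-1-en-2-yl}cyclohexan-1-one | C=C(C[C@@H]1[C@@H](C(=C)C)CC[C@@](C)(O)[C@@H]1O)[C@@H]1CCC(=O)[C@H](Br)C1
F8 | step 5 | bis(triethylsilyl) ether of 9, (1R,2R,3R,4S)-3-(2-bromoprop-2-en-1-yl)-1-methyl-4-(prop-1-en-2-yl)-1,2-bis(triethylsilyloxy)cyclohexane | C=C(Br)C[C@@H]1[C@@H](C(=C)C)CC[C@@](C)(O[Si](CC)(CC)CC)[C@@H]1O[Si](CC)(CC)CC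
F9 | step 5 | alkenyllithium from F8, {3-[(1R,2R,3R,6S)-3-methyl-6-(prop-1-en-2-yl)-2,3-bis(triethylsilyloxy)cyclohexyl]prop-1-en-2-yl}lithium | [Li]C(=C)C[C@@H]1[C@@H](C(=C)C)CC[C@@](C)(O[Si](CC)(CC)CC)[C@@H]1O[Si](CC)(CC)CC
F10 | step 5 | lithium boronate complex of F9 with 2-(1,4-dioxaspiro[4.5]decan-8-yl)-4,4,5,5-tetramethyl-1,3,2-dioxaborolane | [Li+].C=C(C[C@@H]1[C@@H](C(=C)C)CC[C@@](C)(O[Si](CC)(CC)CC)[C@@H]1O[Si](CC)(CC)CC)[B-]1(OC(C)(C)C(C)(C)O1)C1CCC2(CC1)OCCO2
F11 | step 5 | bis(triethylsilyl) ether of 11, 8-{3-[(1R,2R,3R,6S)-3-methyl-6-(prop-1-en-2-yl)-2,3-bis(triethylsilyloxy)cyclohexyl]prop-1-en-2-yl}-1,4-dioxaspiro[4.5]decane | C=C(C[C@@H]1[C@@H](C(=C)C)CC[C@@](C)(O[Si](CC)(CC)CC)[C@@H]1O[Si](CC)(CC)CC)C1CCC2(CC1)OCCO2
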